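Counting the side chain from the OCH2 carbon (C1') to the carbinol carbon C7', the target is cut first at the O7–C1' ether bond to the coumarin (benzene ring A, pyranone ring B). It is then cut at C2'–C1' and C3'–CH3. The feature exploited is the trisubstituted C2'=C3' double bond, in which the C3' methyl group and C1' lie on the same side (E). This pattern arises when CH3 and aluminium add to the same side of a 1-alkyne and the C–Al bond is then exchanged for CH2OH with retention. One operation thus joins alkyne, Me3Al and formaldehyde through two new C–C bonds. Its precursor is the bis(triethylsilyl) ether of (R)-6-methylhept-1-yne-3,6-diol, available in four steps from a lactone.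

Key step: step 5

Remark: hydroxy ynone 4 may equilibrate with its five-membered cyclic hemiketal; the two forms interconvert and are treated here as the open-chain ketone.

Step 1
Reactants: 1 5,5-dimethyldihydrofuran-2(3H)-one; 2 ethynyltrimethylsilane
Product: 4 6-hydroxy-6-methyl-1-(trimethylsilyl)hept-1-yn-3-one, via lithium trimethylsilylacetylide 3 (not isolated)
Conditions: 2, n-BuLi, THF, −78 °C; then 1, −78 °C; AcOH, −78 °C → rt
Reagents that add atoms: none
Why: This is the 1,2-addition of a lithium acetylide to a lactone carbonyl, in which the cyclic lithium hemiketal alkoxide should persist at −78 °C, so that the ketone is released only by the cold acid quench and both a second addition and alkoxide attack on the alkynyl silicon are suppressed; no stereocentre is formed.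

Step 2
Reactants: 4 6-hydroxy-6-methyl-1-(trimethylsilyl)hept-1-yn-3-one
Product: 5 (3R)-6-methyl-1-(trimethylsilyl)hept-1-yne-3,6-diol
Conditions: RuCl(p-cymene)[(R,R)-TsDPEN] (2 mol %, pre-activated with KOH), i-PrOH, rt
Reagents that add atoms: none
Why: In this Noyori–Ikariya asymmetric transfer hydrogenation of an α,β-acetylenic ketone, the Ru–H/N–H pair of the (R,R)-catalyst should deliver hydride and proton through a six-membered outer-sphere transition state with the alkynyl π system next to the η6-arene, which sets C3 (the later C4') as R, leaves the triple bond alone and cannot dehydrogenate the tertiary carbinol.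

Step 3
Reactants: 5 (3R)-6-methyl-1-(trimethylsilyl)hept-1-yne-3,6-diol
Product: 6 (3R)-6-methylhept-1-yne-3,6-diol
Conditions: K2CO3 (cat.), MeOH, rt; filtration through silica, no aqueous work-up
Reagents that add atoms: none
Why: In this methoxide-catalysed protodesilylation of an alkynylsilane, attack at silicon expels the stabilised acetylide, which methanol protonates, and the mildly basic medium touches neither carbinol nor the C3 stereocentre.

Step 4
Reactants: 6 (3R)-6-methylhept-1-yne-3,6-diol
Product: 7 (3R)-3,6-bis(triethylsilyloxy)-6-methylhept-1-yne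
Conditions: TESOTf, 2,6-lutidine, CH2Cl2, −78 → 0 °C
Reagents that add atoms: triethylsilyl trifluoromethanesulfonate (TESOTf) CC[Si](CC)(CC)OS(=O)(=O)C(F)(F)F
Why: In this O-silylation with a silyl triflate and a hindered pyridine base, TESOTf is reactive enough to cap the tertiary and the secondary propargylic hydroxyl in one operation, 2,6-lutidine is too weak to metalate the alkyne C–H, and the C3–O bond is not broken, so the R configuration is kept.

Step 5
Reactants: 7 (3R)-3,6-bis(triethylsilyloxy)-6-methylhept-1-yne; 8 trimethylaluminium; 9 formaldehyde (charged as paraformaldehyde)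
Product: 13 (2E,4R)-4,7-bis(triethylsilyloxy)-3,7-dimethyloct-2-en-1-ol, via alkenyldimethylalane 10 (not isolated), via lithium alkenylalanate 11 (not isolated), via lithium alkoxyaluminate 12 (not isolated)
Conditions: Me3Al, Cp2ZrCl2 (cat.), CH2Cl2, 0 °C → rt; volatiles removed in vacuo; n-BuLi, hexane–THF, −78 → 0 °C; (CH2O)n, THF, 0 °C → rt; H2O, aq. potassium sodium tartrate
Reagents that add atoms: trimethylaluminium C[Al](C)C; formaldehyde (from paraformaldehyde) C=O
Why: Ligand exchange between Cp2ZrCl2 and Me3Al gives a polarised Zr–CH3/Al species that inserts the terminal alkyne of 7 through a concerted four-centre syn addition, and Zr-to-Al transmetalation releases alkenylalane 10 and returns the catalyst (Negishi zirconium-catalysed methylalumination). n-BuLi turns the weakly nucleophilic 10 into alanate 11, which transfers its alkenyl group in preference to methyl or butyl, with retention at C2', to monomeric formaldehyde, giving alkoxyaluminate 12 and then 13 on hydrolysis; the closest known reaction type is the hydroxymethylation of alkenylalanates with paraformaldehyde used for (E)-3-methylalk-2-en-1-ols. No ring is closed and no stereocentre is created; the only new stereoelement is the C2'=C3' geometry, fixed by syn addition followed by retentive capture, so that CH3 and C1' end up cis (E). The step needs regioselectivity (CH3 to C3', metal to C2'), which the terminal alkyne secures by directing the bulky metal to its unsubstituted carbon. It also needs chemoselectivity, secured because 7 carries no acidic or strongly Lewis-basic group, only two hindered triethylsilyl ethers that bind aluminium poorly and tolerate n-BuLi, while aluminium in 10 and 11 sits trans to C4', so O-to-C silyl migration is geometrically excluded. C4' takes part in no bond change, so its R configuration should pass unchanged into 13.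

Step 6
Reactants: 13 (2E,4R)-4,7-bis(triethylsilyloxy)-3,7-dimethyloct-2-en-1-ol; 14 scopoletin (7-hydroxy-6-methoxy-2H-chromen-2-one)
Product: 15 7-{[(2E,4R)-4,7-bis(triethylsilyloxy)-3,7-dimethyloct-2-en-1-yl]oxy}-6-methoxy-2H-chromen-2-one
Conditions: PPh3, DIAD, THF, 0 °C → rt
Reagents that add atoms: none
Why: In this Mitsunobu etherification the acidic 7-OH of ring A protonates the phosphine–azodicarboxylate adduct, and the phenoxide should displace the oxyphosphonium group by SN2 at the unhindered primary allylic C1', which is not stereogenic, leaving the alkene geometry, the silyl ethers and C4' untouched.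

Step 7
Reactants: 15 7-{[(2E,4R)-4,7-bis(triethylsilyloxy)-3,7-dimethyloct-2-en-1-yl]oxy}-6-methoxy-2H-chromen-2-one
Product: 16 7-{[(2E,4R)-4,7-dihydroxy-3,7-dimethyloct-2-en-1-yl]oxy}-6-methoxy-2H-chromen-2-one (CNP0197418.1)
Conditions: HF·pyridine, pyridine, THF, 0 °C → rt
Reagents that add atoms: none
Why: This fluoride-driven cleavage of both triethylsilyl ethers rests on the strength of the Si–F bond, and the pyridine buffer keeps the medium too weakly acidic to ionise the allylic C4' carbinol or the aryl allyl ether and too weakly basic to open the lactone of ring B, so the C–O bond at C4' and its R configuration remain intact.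

Compound list
1 | 5,5-dimethyldihydrofuran-2(3H)-one (γ,γ-dimethyl-γ-butyrolactone) | CC1(C)CCC(=O)O1 | starting material
2 | ethynyltrimethylsilane | C#C[Si](C)(C)C | starting material
3 | lithium (trimethylsilyl)acetylide | [Li+].[C-]#C[Si](C)(C)C | intermediate (not isolated)
4 | 6-hydroxy-6-methyl-1-(trimethylsilyl)hept-1-yn-3-one | C[Si](C)(C)C#CC(=O)CCC(C)(C)O | intermediate
5 | (3R)-6-methyl-1-(trimethylsilyl)hept-1-yne-3,6-diol | C[Si](C)(C)C#C[C@H](O)CCC(C)(C)O | intermediate
6 | (3R)-6-methylhept-1-yne-3,6-diol | C#C[C@H](O)CCC(C)(C)O | intermediate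
7 | (3R)-3,6-bis(triethylsilyloxy)-6-methylhept-1-yne | C#C[C@H](O[Si](CC)(CC)CC)CCC(C)(C)O[Si](CC)(CC)CC | intermediate
8 | trimethylaluminium | C[Al](C)C | starting material
9 | formaldehyde (used as paraformaldehyde) | C=O | starting material
10 | dimethyl[(1E,3R)-3,6-bis(triethylsilyloxy)-2,6-dimethylhept-1-en-1-yl]alane | C[Al](C)/C=C(\C)[C@H](O[Si](CC)(CC)CC)CCC(C)(C)O[Si](CC)(CC)CC | intermediate (not isolated)
11 | lithium butyl(dimethyl)[(1E,3R)-3,6-bis(triethylsilyloxy)-2,6-dimethylhept-1-en-1-yl]aluminate | [Li+].CCCC[Al-](C)(C)/C=C(\C)[C@H](O[Si](CC)(CC)CC)CCC(C)(C)O[Si](CC)(CC)CC | intermediate (not isolated)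
12 | lithium butyl(dimethyl)[(2E,4R)-4,7-bis(triethylsilyloxy)-3,7-dimethyloct-2-en-1-yloxy]aluminate | [Li+].CCCC[Al-](C)(C)OC/C=C(\C)[C@H](O[Si](CC)(CC)CC)CCC(C)(C)O[Si](CC)(CC)CC | intermediate (not isolated)
13 | (2E,4R)-4,7-bis(triethylsilyloxy)-3,7-dimethyloct-2-en-1-ol | OC/C=C(\C)[C@H](O[Si](CC)(CC)CC)CCC(C)(C)O[Si](CC)(CC)CC | intermediate
14 | scopoletin (7-hydroxy-6-methoxy-2H-chromen-2-one) | COc1cc2ccc(=O)oc2cc1O | starting material
15 | 7-{[(2E,4R)-4,7-bis(triethylsilyloxy)-3,7-dimethyloct-2-en-1-yl]oxy}-6-methoxy-2H-chromen-2-one | COc1cc2ccc(=O)oc2cc1OC/C=C(\C)[C@H](O[Si](CC)(CC)CC)CCC(C)(C)O[Si](CC)(CC)CC | intermediate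
16 | 7-{[(2E,4R)-4,7-dihydroxy-3,7-dimethyloct-2-en-1-yl]oxy}-6-methoxy-2H-chromen-2-one | COc1cc2ccc(=O)oc2cc1OC/C=C(\C)[C@H](O)CCC(C)(C)O | target

Total step count: 7
Longest linear sequence: 7 steps (1 → 16)

Steps most likely to fail

1. Step 5.
- **What may go wrong:** The carbometalation may be slow or incomplete because the propargylic silyloxy group crowds and weakly coordinates the metals. Regiocontrol may erode, a silyl ether may be lost on long exposure to the Lewis-acidic medium, and the C–Al bond may be protonated before formaldehyde is captured. A measured amount of water added to the Me3Al is the first adjustment of conditions.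
- **Fallback (sets out from 7, returns at 13):** The order in which the two carbons are introduced is inverted. Deprotonation of 7 with n-BuLi and hydroxymethylation with paraformaldehyde should give (4R)-4,7-bis(triethylsilyloxy)-7-methyloct-2-yn-1-ol F1. Hydroxyl-directed trans-hydroalumination with NaAlH2(OCH2CH2OMe)2 places aluminium on C3', cis to C1', and iodinolysis with I2 should give (2Z,4R)-3-iodo-4,7-bis(triethylsilyloxy)-7-methyloct-2-en-1-ol F2. Me2CuLi then replaces iodine by methyl with retention and delivers 13.

2. Step 1.
- **What may go wrong:** The tetrahedral adduct may collapse before the quench, which would allow a second acetylide addition. The alkoxide may strip the alkynyl silyl group, and enolisation of the lactone may compete.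
- **Fallback (sets out from 1, returns at 4):** The C–C bond is made at the aldehyde oxidation level and the ketone is installed afterwards. Reduction of 1 with i-Bu2AlH (CH2Cl2, −78 °C) should give 5,5-dimethyloxolan-2-ol F3. This lactol reacts through its open hydroxy aldehyde form with an excess of 3 to give racemic 6-methyl-1-(trimethylsilyl)hept-1-yne-3,6-diol F4. MnO2 in CH2Cl2 oxidises only the propargylic carbinol, since the tertiary one cannot be oxidised, and gives 4.

3. Step 2.
- **What may go wrong:** The ketone may be sequestered as its hemiketal, so that hydrogen transfer stalls. Traces of base may remove the alkynyl silyl group, and the free alkyne terminus would then deactivate the catalyst. Reversible hydrogen transfer may erode the facial selectivity.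
- **Fallback (sets out from 4, returns at 7):** The hydroxyl is masked first, and the stereocentre is set by a stoichiometric chiral organoborane instead of a metal catalyst. TESOTf and 2,6-lutidine should give 6-methyl-6-(triethylsilyloxy)-1-(trimethylsilyl)hept-1-yn-3-one F5. Midland reduction follows, using B-isopinocampheyl-9-borabicyclo[3.3.1]nonane derived from (+)-α-pinene. It transfers its β-hydride through a cyclic six-membered transition state with the slim alkynyl group in the crowded position, and should give (3R)-6-methyl-6-(triethylsilyloxy)-1-(trimethylsilyl)hept-1-yn-3-ol F6. K2CO3 in MeOH gives (3R)-6-methyl-6-(triethylsilyloxy)hept-1-yn-3-ol F7, and TESCl with imidazole closes the detour at 7.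

Further compounds
F1 | step 5 | (4R)-4,7-bis(triethylsilyloxy)-7-methyloct-2-yn-1-ol | OCC#C[C@H](O[Si](CC)(CC)CC)CCC(C)(C)O[Si](CC)(CC)CC
F2 | step 5 | (2Z,4R)-3-iodo-4,7-bis(triethylsilyloxy)-7-methyloct-2-en-1-ol | OC/C=C(\I)[C@H](O[Si](CC)(CC)CC)CCC(C)(C)O[Si](CC)(CC)CC
F3 | step 1 | 5,5-dimethyloxolan-2-ol (racemic lactol) | CC1(C)CCC(O)O1
F4 | step 1 | racemic 6-methyl-1-(trimethylsilyl)hept-1-yne-3,6-diol | C[Si](C)(C)C#CC(O)CCC(C)(C)O
F5 | step 2 | 6-methyl-6-(triethylsilyloxy)-1-(trimethylsilyl)hept-1-yn-3-one | C[Si](C)(C)C#CC(=O)CCC(C)(C)O[Si](CC)(CC)CC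
F6 | step 2 | (3R)-6-methyl-6-(triethylsilyloxy)-1-(trimethylsilyl)hept-1-yn-3-ol | C[Si](C)(C)C#C[C@H](O)CCC(C)(C)O[Si](CC)(CC)CC
F7 | step 2 | (3R)-6-methyl-6-(triethylsilyloxy)hept-1-yn-3-ol | C#C[C@H](O)CCC(C)(C)O[Si](CC)(CC)CC
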